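(All runs stem from a simulated flask with constants of no real substance, and the scatter is random.)

**The trap.** A flat top on a curve looks like a flask that has stopped, but a level reading can also be making and loss in balance, so I did not read these tops as an end.

| flask | starting material | coupling partner | target | time |
|---|---|---|---|---|
| spring | 0.0500 M | 0.0500 M |  |  |
| summer | 0.0500 M | 0.0750 M |  |  |
| autumn | 0.0250 M | 0.0500 M |  |  |
| dusk | 0.0500 M | 0.0500 M | 0.0250 M | 17 min |

| run | time / min | [target] / M |
|---|---|---|
| spring run | 1.3 | 0.00210 |
| spring run | 3.9 | 0.00582 |
| spring run | 7.5 | 0.00909 |
| spring run | 12 | 0.01111 |
| spring run | 17 | 0.01201 |
| summer run | 1.3 | 0.00462 |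
| summer run | 3.9 | 0.01191 |
| summer run | 7.5 | 0.01751 |
| summer run | 12 | 0.01973 |
| summer run | 17 | 0.02064 |
| autumn run | 1.3 | 0.00146 |
| autumn run | 3.9 | 0.00409 |
| autumn run | 7.5 | 0.00605 |
| autumn run | 12 | 0.00797 |
| autumn run | 17 | 0.00872 |

(standard deviation of a reading: 2 × 10⁻⁴ M)

- Overall: starting material + coupling partner -> target.
- Constant volume, constant temperature.
- What is held in complexes is read along with the free species.
- "The second partner" is coupling partner.
- An order is taken over about fifteen percent of the charge, up and down.
- A share of target counts the target that was charged too.

1. apparent order in [coupling partner] of the starting rate, round the charge of the spring run (the rate where two percent of its starting material have turned into target)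
2. apparent order in [starting material] of the starting rate, round the charge of the spring run (the rate where two percent of its starting material have turned into target) (one fixed amount of target, the same in the runs compared)
3. target in the dusk run at 17 min, as a share of the starting material charged

**Fastest rung.** Ratios of first readings gave orders of 1.94 in [coupling partner] and 0.524 in [starting material]. I rounded these to 2 and 0.5. The spring run charges both equally, so its rate falls as the remaining fraction to the power 2.50. Dividing its first reading by its time and putting back the small depletion gave a spring starting rate of 1.70 mM min⁻¹. On that law, the spring rate of making drops to half in 10.1 min.

**Middle rung.** The same law, with nothing lost, gives 17.0 mM by 17 min in the spring run, yet the reading there is 0.01201 M. I read that gap of 5.03 mM as a first-order loss of target, which was an assumption, and no small correction. Dividing the gap by the area under the spring readings, 8.50 M·s, gave a loss constant of 0.0355 min⁻¹. Target then falls to half in 19.5 min, slower than the making fades.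

**Slowest rung.** Turning the whole spring charge over at the starting rate takes 29.4 min, longer still.

**The rule.** I carried the survival share, the fraction of target present at the start that still stands at the asked time: 0.547. If charged target leaves the making untouched, the dusk run holds the spring reading plus its charge times that share, which is 51.4% of its starting material.

**The forecast.** It gave 1.9, 0.5 and 72%, on the ground that “Early rates fall no faster than depletion predicts”. Its dusk figure stood above mine.

**The result.** The orders came out at 2.1 and 0.59, and the dusk run at 48.8%.

    starting material + 2 coupling partner → target + coupling partner (72.00 M⁻² min⁻¹)
    2 starting material ⇌ idle substrate dimer, settled at all times (171.0 M⁻¹)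
    target → decomposed product (0.04194 min⁻¹)

Taking the spring reading from the dusk amount leaves a survival share of 0.495 of the charged target, against my 0.547. Putting the spring gap and the 11.3 mM of charged target that my share lets go back onto my dusk figure gives 84.1% for a dusk flask that loses nothing. The simulated dusk run without the passing of target into decomposed product reaches 86.3%, against 48.8% with it.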